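What I want from each flask is the E left over after 5.0 min, since what has gone has become Q or sits on the catalyst, and the flasks differ in their loading of G.

    E.Z → G + Q (k1 = 0.105 /s)
    E + Z ⇌ E.Z (K2 = 7.00 /M, k2 = 1.03 /M/s)
    X + G ⇌ X.G (K3 = 2.9 /M, k3 = 0.764 /M/s)
    X.G → J + Z (k4 = 0.189 /s)

| flask | E | X | G | time |
|---|---|---|---|---|
| south-west | 0.17 M | 0.187 M | 4.0 mM | 5.0 min |
| north | 0.17 M | 0.187 M | 6.0 mM | 5.0 min |
| south | 0.17 M | 0.187 M | 10 mM | 5.0 min |
| north-east | 0.17 M | 0.187 M | 15 mM | 5.0 min |
| north-west | 0.17 M | 0.187 M | 20 mM | 5.0 min |

- amount of Q at the end, in percent of the E charged for south-west, north, south, north-east, north-west, in this order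
- the shape of the row from first to last (falls, then rises / rises all the way / rises, then falls / hardly changes / falls all the way)

- "hardly changes" means that all values lie within two and a half points (for a concentration: within two and a half percent of the largest)
- run time (south-west): 5.0 min

I follow one catalyst unit through G, X.G, Z, E.Z and back to G, and I take the forms as steady, so each holds a share of the catalyst in proportion to its stay per round. X.G stays 5.29 s per round, the inverse of the constant of the step that releases J. E.Z stays 9.52 s, the inverse of the constant of the step that releases Q.

Z and G wait for a partner, and their waits are stretched by returns. Z binds charged E in 5.71 s, but E.Z falls back 1.40 times per passage forward, so Z waits 13.7 s per round. G binds charged X in 7.00 s, X.G falls back 1.39 times per passage forward, and G waits 16.8 s, the longest stay, while that of X.G is the shortest.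

The sum is 45.3 s, and this is what I carry: the round time, the time one catalyst unit needs to pass once through the cycle, the inverse of the usual turnover frequency.

The next rung is the run, 6.62 rounds long. The top rung is the life of E, its charge divided by the loading of G per round: 32.1 min in south-west and 6.42 min in north-west. The round is shorter than even the north-west life, so the forms can follow the fall of E and X.

The waits of Z and G make up 67.3% of the round, and they stretch as E and X fall. As a rough estimate I let the whole round stretch in proportion to the E left, which makes E pseudo-first-order. Q is then one minus the exponential of minus run over life: 14.4%, 20.8%, 32.3%, 44.3%, 54.1%, a row that rises from first to last.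

The forecast gives 14%, 20.5%, 32%, 44.5% and 55%, and says the row rises all the way, from a cycle “turning over about once every 45 s”. Its last point stands higher than mine.

The flasks give 14.1%, 20.6%, 32.4%, 45.0% and 55.6%, and the row rises all the way. In north-west at 5.00 min, 43% of the E and 44% of the X are left. Put into the round time, these leave the stays of X.G and E.Z as they were and stretch the two waits, so by this reckoning the north-west round becomes 85.1 s, and the catalyst turns at about half its pace at the charge. G's wait is 44.9% of that round, and north-west holds 45.2% of its catalyst as G at 5.00 min.

The constants are assumed; no experiment stands behind them.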